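**Retrosynthetic overview**
1. Last step: the furan ring and the C3–C1′ bond (isoflavone numbering) are cut together, giving the 2-(pyrrolidin-1-yl)chromone 10 and ring B as its p-quinone 16. C3 and C1′ are both innately nucleophilic, so ring B enters with reversed polarity (the quinone is the acceptor form of the trioxygenated arene).
2. 10 comes from the 2-(methylsulfanyl)chromone 9, and 9 from acetophenone 6 plus CS2 (pyranone ring C).
3. 6 comes from phloroacetophenone 1: the para-OH is blocked as a pivalate, isoprene is annulated onto an ortho-OH, then the last free ring carbon is C-prenylated.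
4. 16 comes from 2,2-dimethylchroman-5-ol 15, from chromanone 13, from 2′,6′-dihydroxyacetophenone 11 and acetone.
5. Ring order: dihydropyran on ring A, then pyranone ring C; dihydropyran on ring B in a separate branch; furan ring last.

Assumption: the target has no stereocentre and no stereogenic double bond, so it is achiral and the constitution alone defines the required compound.

**Route**

Step 1
Reactants: 1 2′,4′,6′-trihydroxyacetophenone (anhydrous)
Product: 2 4-acetyl-3,5-dihydroxyphenyl pivalate
Conditions: PivCl (1.0 equiv), Et3N (1.05 equiv), THF, −20 to 0 °C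
Reagents that add atoms: pivaloyl chloride, CC(C)(C)C(Cl)=O
Why: Base-mediated O-acylation goes to the most acidic, non-chelated para-OH, because both ortho-OH groups are hydrogen-bonded to and shielded by the acetyl group.

Step 2
Reactants: 2 4-acetyl-3,5-dihydroxyphenyl pivalate
Product: 4 8-acetyl-7-hydroxy-2,2-dimethylchroman-5-yl pivalate, via ring-prenylated phenol 3 (not isolated)
Conditions: isoprene (1.3 equiv), Amberlyst-15, THF–heptane, 65 °C, sealed vessel
Reagents that add atoms: isoprene, C=CC(C)=C
Why: Acid-catalysed Friedel–Crafts prenylation at one of the two equivalent free ring carbons is followed by Markovnikov hydroalkoxylation by the only adjacent free OH (the ortho-OH, since the para oxygen is esterified), so this phenol–isoprene chroman annulation can only place the acetyl group next to the ring oxygen.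

Step 3
Reactants: 4 8-acetyl-7-hydroxy-2,2-dimethylchroman-5-yl pivalate
Product: 6 1-[5,7-dihydroxy-2,2-dimethyl-6-(3-methylbut-2-en-1-yl)chroman-8-yl]ethanone, via diphenol 5 (not isolated)
Conditions: KOH (4 equiv), MeOH–H2O, rt, 1 h; then prenyl bromide (1.2 equiv), 0 °C
Reagents that add atoms: prenyl bromide, CC(C)=CCBr
Why: Saponification frees the second phenol, and the bis-phenoxide is alkylated at its only unsubstituted ring carbon, which is ortho to both oxygens (C-prenylation of an acylphloroglucinol-type ambident phenoxide in protic medium).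

Step 4
Reactants: 6 1-[5,7-dihydroxy-2,2-dimethyl-6-(3-methylbut-2-en-1-yl)chroman-8-yl]ethanone
Product: 9 5-hydroxy-2,2-dimethyl-6-(3-methylbut-2-en-1-yl)-8-(methylsulfanyl)-3,4-dihydro-2H,10H-pyrano[2,3-f]chromen-10-one, via lithium beta-oxodithioate 7 (not isolated), via ketene dithioacetal 8 (not isolated)
Conditions: LiN(SiMe3)2 (4.0 equiv), THF, −78 to 0 °C; CS2 (1.1 equiv), 0 °C; MeI (2.1 equiv), 0 to 45 °C
Reagents that add atoms: carbon disulfide, S=C=S; iodomethane, CI
Why: The lithium polyanion (two phenoxides plus the ketone enolate, as in polyanion acylations of unprotected hydroxyacetophenones) adds through carbon to CS2, the soft dithiolate is S-methylated twice, and the ortho-phenoxide closes the pyranone by addition–elimination with loss of MeS− (CS2-based 2-(methylsulfanyl)chromone synthesis).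

Step 5
Reactants: 9 5-hydroxy-2,2-dimethyl-6-(3-methylbut-2-en-1-yl)-8-(methylsulfanyl)-3,4-dihydro-2H,10H-pyrano[2,3-f]chromen-10-one
Product: 10 5-hydroxy-2,2-dimethyl-6-(3-methylbut-2-en-1-yl)-8-(pyrrolidin-1-yl)-3,4-dihydro-2H,10H-pyrano[2,3-f]chromen-10-one
Conditions: pyrrolidine (10 equiv), EtOH, 80 °C, sealed tube
Reagents that add atoms: pyrrolidine, C1CCNC1
Why: Addition–elimination at the beta-carbon of the vinylogous thioester (chromone C2) replaces MeS by the secondary amine, the standard entry to 2-aminochromones.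

Step 6
Reactants: 11 2′,6′-dihydroxyacetophenone
Product: 13 5-hydroxy-2,2-dimethylchroman-4-one, via aldol enone 12 (not isolated)
Conditions: acetone (3 equiv), pyrrolidine (0.5 equiv), EtOH, 60 °C
Reagents that add atoms: acetone, CC(C)=O
Why: Kabbe condensation, in which pyrrolidine mediates the crossed aldol condensation of the methyl ketone with acetone and one of the two equivalent ortho-OH groups then closes the ring by oxa-Michael addition.

Step 7
Reactants: 13 5-hydroxy-2,2-dimethylchroman-4-one
Product: 15 2,2-dimethylchroman-5-ol, via benzylic alcohol 14 (not isolated)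
Conditions: Et3SiH (3 equiv), CF3CO2H, 0 °C to rt
Reagents that add atoms: none
Why: Ionic hydrogenation, in which the doubly ortho-oxygenated aryl ketone is protonated and reduced twice by hydride transfer through a stabilised benzylic cation to the methylene.

Step 8
Reactants: 15 2,2-dimethylchroman-5-ol
Product: 16 2,2-dimethylchroman-5,8-dione
Conditions: (KSO3)2NO (Fremy's salt, 2.2 equiv), KH2PO4, acetone–H2O, 0 °C to rt
Reagents that add atoms: potassium nitrosodisulfonate, [K+].[K+].[O]N(S(=O)(=O)[O-])S(=O)(=O)[O-]
Why: Teuber oxidation, in which a phenol with a free para position is oxidised by the nitroxyl radical to the p-quinone.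

Step 9
Reactants: 10 5-hydroxy-2,2-dimethyl-6-(3-methylbut-2-en-1-yl)-8-(pyrrolidin-1-yl)-3,4-dihydro-2H,10H-pyrano[2,3-f]chromen-10-one; 16 2,2-dimethylchroman-5,8-dione
Product: 18 CNP0081329.0 (target coumaronochromone), via hydroquinone Michael adduct 17 (not isolated)
Conditions: 16 (1.05 equiv, slow addition), AcOH, N2, 25 to 60 °C
Reagents that add atoms: none
Why: Proposed new method: a Nenitzescu-type formal [3+2] annulation in which ring B reacts as its polarity-reversed quinone; the push–pull ketene N,O-acetal carbon C3 of 10 adds in Michael fashion to C6 of 16, which is beta to the more electrophilic C8 carbonyl because the ring oxygen deactivates the C5 carbonyl as a vinylogous ester (the same sense as alkoxy-p-quinones in Nenitzescu reactions); the adduct tautomerises to hydroquinone 17, whose C5 hydroxyl ortho to the new bond attacks chromone C2 and expels pyrrolidine to aromatise the furan; the closest known reaction type is the Nenitzescu 5-hydroxybenzofuran synthesis from tertiary enaminones and p-benzoquinones, and no stereocentre is formed.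

**Compound list**
1 | 2′,4′,6′-trihydroxyacetophenone | CC(=O)c1c(O)cc(O)cc1O | starting material
2 | 4-acetyl-3,5-dihydroxyphenyl pivalate | CC(=O)c1c(O)cc(OC(=O)C(C)(C)C)cc1O | intermediate
3 | 4-acetyl-3,5-dihydroxy-2-(3-methylbut-2-en-1-yl)phenyl pivalate (not isolated) | CC(=O)c1c(O)cc(OC(=O)C(C)(C)C)c(CC=C(C)C)c1O | intermediate
4 | 8-acetyl-7-hydroxy-2,2-dimethylchroman-5-yl pivalate | CC(=O)c1c(O)cc(OC(=O)C(C)(C)C)c2c1OC(C)(C)CC2 | intermediate
5 | 1-(5,7-dihydroxy-2,2-dimethylchroman-8-yl)ethanone (not isolated, as dipotassium salt) | CC(=O)c1c(O)cc(O)c2c1OC(C)(C)CC2 | intermediate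
6 | 1-[5,7-dihydroxy-2,2-dimethyl-6-(3-methylbut-2-en-1-yl)chroman-8-yl]ethanone | CC(=O)c1c(O)c(CC=C(C)C)c(O)c2c1OC(C)(C)CC2 | intermediate
7 | 3-[5,7-dihydroxy-2,2-dimethyl-6-(3-methylbut-2-en-1-yl)chroman-8-yl]-3-oxopropanedithioic acid (not isolated, as lithium salt) | SC(=S)CC(=O)c1c(O)c(CC=C(C)C)c(O)c2c1OC(C)(C)CC2 | intermediate
8 | 1-[5,7-dihydroxy-2,2-dimethyl-6-(3-methylbut-2-en-1-yl)chroman-8-yl]-3,3-bis(methylsulfanyl)prop-2-en-1-one (not isolated) | CSC(SC)=CC(=O)c1c(O)c(CC=C(C)C)c(O)c2c1OC(C)(C)CC2 | intermediate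
9 | 5-hydroxy-2,2-dimethyl-6-(3-methylbut-2-en-1-yl)-8-(methylsulfanyl)-3,4-dihydro-2H,10H-pyrano[2,3-f]chromen-10-one (a 7-hydroxy-2-(methylsulfanyl)-8-prenylchromone with the dimethyldihydropyran fused at chromone C5 (O) and C6) | CSc1cc(=O)c2c(o1)c(CC=C(C)C)c(O)c1c2OC(C)(C)CC1 | intermediate
10 | 5-hydroxy-2,2-dimethyl-6-(3-methylbut-2-en-1-yl)-8-(pyrrolidin-1-yl)-3,4-dihydro-2H,10H-pyrano[2,3-f]chromen-10-one | O=c1cc(N2CCCC2)oc2c(CC=C(C)C)c(O)c3c(c12)OC(C)(C)CC3 | intermediate
11 | 2′,6′-dihydroxyacetophenone | CC(=O)c1c(O)cccc1O | starting material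
12 | 1-(2,6-dihydroxyphenyl)-3-methylbut-2-en-1-one (not isolated) | CC(C)=CC(=O)c1c(O)cccc1O | intermediate
13 | 5-hydroxy-2,2-dimethylchroman-4-one | CC1(C)CC(=O)c2c(O)cccc2O1 | intermediate
14 | 2,2-dimethylchroman-4,5-diol (racemic, not isolated) | CC1(C)CC(O)c2c(O)cccc2O1 | intermediate
15 | 2,2-dimethylchroman-5-ol | CC1(C)CCc2c(O)cccc2O1 | intermediate
16 | 2,2-dimethylchroman-5,8-dione | CC1(C)CCC2=C(O1)C(=O)C=CC2=O | intermediate
17 | 9-(5,8-dihydroxy-2,2-dimethylchroman-6-yl)-5-hydroxy-2,2-dimethyl-6-(3-methylbut-2-en-1-yl)-8-(pyrrolidin-1-yl)-3,4-dihydro-2H,10H-pyrano[2,3-f]chromen-10-one (not isolated) | O=c1c(-c2cc(O)c3c(c2O)CCC(C)(C)O3)c(N2CCCC2)oc2c(CC=C(C)C)c(O)c3c(c12)OC(C)(C)CC3 | intermediate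
18 | CNP0081329.0: benzofuro[2,3-b]chromen-4-one (coumaronochromone) in which ring A carries a 2,2-dimethyldihydropyran fused at C5 (O) and C6, a 7-OH and an 8-prenyl group, and ring B carries a 2,2-dimethyldihydropyran fused at C4′ (O) and C3′ and a 5′-OH (isoflavone numbering); achiral | CC(C)=CCc1c(O)c2c(c3c(=O)c4c(oc13)oc1c3c(c(O)cc14)OC(C)(C)CC3)OC(C)(C)CC2 | target

**Step count and risks**
Total: 9 steps. Longest linear sequence: 6 steps (steps 1, 2, 3, 4, 5, 9); the ring B branch is steps 6–8.

The three steps most likely to fail: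

Step 9 (the annulation is unprecedented for 2-aminochromones; C3 may be too weakly nucleophilic, or the amine may not be expelled). The fallback sets out from 6 (with 16) and comes back at 18. It keeps the quinone as acceptor but changes the order of ring closure. Compound 6 is condensed with tert-butoxybis(dimethylamino)methane (toluene, 80 °C) to give the enaminone F3. F3 and 16 in AcOH undergo the classical Nenitzescu benzofuran reaction (Michael addition, closure of the hydroquinone OH onto the iminium carbon, loss of HNMe2) to give the 3-aroyl-5-hydroxybenzofuran F4. The ring A phenol ortho to the ketone is then closed onto furan C2 by base-mediated oxa-Michael addition with in-situ dehydrogenation (I2, K2CO3, DMSO, as in the chalcone-to-flavone oxidation), giving 18.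

Step 3 (O-alkylation, double alkylation and solvolysis of prenyl bromide compete with C-prenylation). The fallback sets out from 4 and comes back at 6. Compound 4 is saponified (KOH, MeOH) and the diphenol 5 is isolated. Its non-chelated 5-OH is alkylated with methyl 2-methylbut-3-en-2-yl carbonate and Pd(PPh3)4 in THF to give the tert-prenyl ether F1. Thermal aromatic Claisen rearrangement (N,N-diethylaniline, 150 °C) then moves the allyl unit, with inversion, to the only free ortho carbon and gives 6.

Step 4 (the polyanion may not form cleanly, and MeI may O-methylate a phenoxide). The fallback sets out from 6 and comes back at 10, bypassing 9 and all methylation. Compound 6 is treated with KOt-Bu and CS2 in THF; after acidic work-up the dithioate 7 cyclises with loss of H2S to the 4-hydroxy-2-thioxochromene F2. F2 is condensed with pyrrolidine (toluene, reflux), which replaces the thiocarbonyl sulfur with loss of H2S and gives 10.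

**Further compounds**
F1 | step 3 | 1-[7-hydroxy-2,2-dimethyl-5-(2-methylbut-3-en-2-yloxy)chroman-8-yl]ethanone | CC(=O)c1c(O)cc(OC(C)(C)C=C)c2c1OC(C)(C)CC2
F2 | step 4 | 5,10-dihydroxy-2,2-dimethyl-6-(3-methylbut-2-en-1-yl)-3,4-dihydro-2H,8H-pyrano[2,3-f]chromene-8-thione | S=c1cc(O)c2c(o1)c(CC=C(C)C)c(O)c1c2OC(C)(C)CC1
F3 | step 9 | (E)-3-(dimethylamino)-1-[5,7-dihydroxy-2,2-dimethyl-6-(3-methylbut-2-en-1-yl)chroman-8-yl]prop-2-en-1-one | CN(C)/C=C/C(=O)c1c(O)c(CC=C(C)C)c(O)c2c1OC(C)(C)CC2
F4 | step 9 | [5,7-dihydroxy-2,2-dimethyl-6-(3-methylbut-2-en-1-yl)chroman-8-yl](5-hydroxy-7,7-dimethyl-8,9-dihydro-7H-furo[2,3-f]chromen-3-yl)methanone | O=C(c1coc2c1cc(O)c1c2CCC(C)(C)O1)c1c(O)c(CC=C(C)C)c(O)c2c1OC(C)(C)CC2
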